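## The problem

The target (24) is a flavanone–flavone dimer: a naringenin unit and an apigenin unit joined by a single bond between C3 of the flavanone and C3 of the flavone. Both of these carbons are donor positions, each α to its own C4 ketone, so the inter-unit bond cannot be made by adding one unit to the other as nucleophile and electrophile. One partner must be reversed in polarity, or the bond must arise by rearrangement. The two stereocentres, C2 and C3 of the flavanone ring, are trans and (2S,3R). C3 sits between the ketone and the flavone, epimerises readily and will follow C2 into the diequatorial trans arrangement, so only C2 needs control in the absolute sense. C2 is itself fragile: base opens ring C by β-elimination of the phenoxide and racemises it, most easily once the 4-hydroxyphenyl group is free. The six phenols must therefore be unmasked last, under neutral conditions. On the way, chromones without a C2 substituent and 3-formylchromones are opened at C2 by hydroxide and amines, and the phloroglucinol rings are open to electrophiles. The enabling feature is that, read from the flavanone side, the flavone is the 3-aryl group of an isoflavanone. Its C3 is the β carbon of the O1–C2=C3 enol ether of ring C and should bridge to a neighbouring cationic centre as the ipso carbon of a 4-alkoxyphenyl ring does, so the C3–C3 bond can be made the way isoflavones are made, by a 1,2-shift from the β to the α carbon of a chalcone.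

## Retrosynthesis

**24 from 23.** Only the six O–benzyl bonds are cut. Benzyl ethers are chosen because hydrogenolysis is neutral, whereas methyl, acyl or acetal groups at six positions would need Lewis acid, base or hot acid, all of which threaten C2. The forward step must cleave six benzyl aryl ethers and leave the benzylic C2–O1 bond, the ketone and the flavone double bond alone.

**23 from 22.** No bond is cut; 23 is taken from its racemate 22 on a chiral stationary phase. The neighbouring option, a catalyst-controlled addition of an arylboron reagent that would set C2 directly, is established only for chromones with no substituent at C3. Here the acceptor carries a very large one, and a second untested reaction straight after the key step would make the plan depend on two unproven events in a row. Separation costs half the material at first pass, but the unwanted enantiomer can be racemised through the same reversible ring opening and recycled.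

**22 from 18 and 19.** The C2–aryl bond is cut, giving the flat, achiral bichromone 18 and an aryl nucleophile from bromide 19. This is preferred to opening ring C at O1–C2 because the two pyranone rings of 18 differ where it matters. The flavone half has a fully substituted β carbon; the other half has C2–H and is the only acceptor an organocopper reagent will take. The forward reaction must add at that C2 only, and protonation must end in the thermodynamic trans arrangement.

**18 from 15.** The chromone ring without a C2 substituent is cut at O1–C2. It is the cyclisation product of a β-keto acetal onto an ortho phenol, the closing step of the chalcone route to isoflavones. Precursor 15 is open-chain, and its acetal carbon, the future C2, is already at the aldehyde oxidation level. The phenol is carried as a MOM ether so that the acid that closes the ring also frees it.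

**15 from 13.** The bond between flavone C3 and the α carbon is cut and the flavone is reattached to the β carbon, which is the reverse of a 1,2-shift. The conservative neighbour is a cross-coupling of the two C3 positions, and it is kept in reserve. The rearrangement is preferred because it forms the crowded bond intramolecularly through a bridged ion and would extend the chalcone-to-isoflavone logic to a heteroaryl migrating group. Precursor 13 is an enone assembled from a methyl ketone and an aldehyde. The oxidant must make the flavonyl group, and nothing else, migrate.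

**13 from 3 and 9.** The Cα=Cβ double bond is cut, an aldol condensation. A hydroxide-mediated condensation would be shortest, but hydroxide attacks C2 of the 3-formylchromone 9. The bond is therefore made with the preformed lithium enolate of 3, followed by elimination. The 2'-oxygen of 3 is a MOM ether so that no free phenol is present during the enolate chemistry or the oxidation.

**9 from 7, 7 from 5, 5 from 2 and 4.** The C3–CHO bond is cut to flavone 7 (lithiation at C3, then DMF). Flavone 7 is cut at O1–C2 and dehydrogenated back to chalcone 5, which is cut at its double bond to ketone 2 and aldehyde 4. Against building a 3-iodoflavone from an ynone and formylating it with palladium, this is shorter and uses the same ketone 2 as the other half. Hydroxide is harmless in the condensation to 5 because no chromone is present yet.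

**3 from 2, 2 from 1.** Only O–C bonds to protecting groups are cut. Ketone 2 is the branch point for both halves, so the whole skeleton comes from phloroacetophenone 1, aldehyde 4 and bromide 19.

## Roads not taken

**Alternative 1:** The cut is C2–C3 of the flavanone. The α-diazoketone A1 carries the flavonyl group on the diazo carbon and a 4-(methoxymethoxy)benzyl ether ortho to the ketone on ring A. Rh2(PTTL)4 (dirhodium tetrakis[N-phthaloyl-tert-leucinate]), with the enantiomer chosen for the (2S) flavanone, would decompose A1, and the carbene would insert into the benzylic C–H bond to close ring C and give A2.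

- **Merits:** The catalyst sets C2 in the ring-forming step, the C–H bond is doubly activated (benzylic and next to oxygen), and C3 can be equilibrated to trans. In stereocontrol this road is better than the chosen plan, which separates enantiomers.
- **Weak points:** A1 already contains the C3–C3 bond, so the hardest bond is left to another, unnamed method. The insertion must close a six-membered ring, whereas such carbenes prefer five-membered closure. The ether oxygen lies five atoms from the carbene carbon, and capture by that oxygen followed by a 1,2-benzyl shift is the usual fate of ortho-alkoxyaryl diazoketones. The mixed silyl and MOM protection must then be removed with fluoride and acid next to a labile C2.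
- **Comparison:** The chosen plan makes the inter-unit bond itself, and every reaction after its key step has precedent.

**Alternative 2:** The cuts are C3–C4 and O1–C2. A chiral BINOL-derived phosphoric acid would dehydrate salicyl alcohol A3 to an ortho-quinone methide, which would add across the (E)-styrylflavone A4 to give flavan A5.

- **Merits:** It is the most convergent road: two bonds, ring C and both stereocentres in one catalytic step, with trans following from the alkene geometry. The C3–C3 precursor bond in A4 is an ordinary sp2–sp2 bond. In convergence and catalytic stereocontrol it is better than the chosen plan.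
- **Weak points:** C4 of A5 is a methylene group. Oxidising it to the ketone (which would give 23) must distinguish it from six benzyl ether CH2 groups and from C2–H, which is also benzylic and next to oxygen; no reagent does this reliably. The quinone methide from A3 is unsubstituted at its methylene carbon, while this catalysis is established for aryl-substituted ones. The alkene of A4 is hindered and conjugated to the flavone carbonyl.
- **Comparison:** The chosen plan carries C4 as a ketone from the first step and needs no late oxidation.

**Alternative 3:** No skeletal bond is cut. Two hydrogens are added to one half of the symmetric biflavone A6. Copper hydride from Cu(OAc)2, DTBM-SEGPHOS and a silane would deliver hydride to C2 of one flavone half, and protonation at C3 would give A7.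

- **Merits:** It is the shortest road. A6 comes from one flavone by homo-coupling at C3, and one catalytic step creates both stereocentres. If the reduction worked it would beat the chosen plan in length and in stereocontrol, and the experiment is cheap to try.
- **Weak points:** Hydride must go to a fully substituted β carbon of a tetrasubstituted, vinylogous-ester enone flanked by the second flavone. Ligated copper hydride is established for β,β-disubstituted acceptors without an α substituent, and it also reduces aryl ketones at the carbonyl. The 3,3' axis of A6 has four ortho substituents and may be configurationally stable, so the catalyst would face a racemate of atropisomers. Both halves are equally reactive, so stopping after one reduction is not assured.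
- **Comparison:** The chosen plan differentiates the two halves from the start and rests its late steps on known reactivity. That is all it has to set against the brevity of this road.

Key step: step 7

Assumption: aldehyde 4 and bromide 19 are bought. All chiral compounds before step 10 are racemic or stereoisomer mixtures and are written without stereodescriptors, except 22, whose SMILES lists both trans enantiomers.

Shorthand: "Fl" means the 5,7-bis(benzyloxy)-2-[4-(benzyloxy)phenyl]-4-oxo-4H-chromen-3-yl group.

Step 1
Reactants: 1 2',4',6'-trihydroxyacetophenone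
Product: 2 1-[2,4-bis(benzyloxy)-6-hydroxyphenyl]ethan-1-one
Conditions: BnBr (2.1 equiv.), K2CO3, DMF, 0 °C to rt
Reagents that add atoms: benzyl bromide, BrCc1ccccc1
Why: Williamson ether synthesis; the para and one ortho hydroxyl are alkylated, while the remaining ortho hydroxyl is held in a hydrogen bond to the acetyl group and stays free when benzyl bromide is limited to two equivalents.

Step 2
Reactants: 2 1-[2,4-bis(benzyloxy)-6-hydroxyphenyl]ethan-1-one
Product: 3 1-[2,4-bis(benzyloxy)-6-(methoxymethoxy)phenyl]ethan-1-one
Conditions: NaH, DMF, 0 °C; MeOCH2Cl, 0 °C to rt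
Reagents that add atoms: chloromethyl methyl ether, COCCl
Why: O-alkylation of the sodium phenoxide with an α-chloro ether; the MOM group masks the 2'-oxygen through steps 6 and 7 and is the only ether that the acid of step 8 removes.

Step 3
Reactants: 2 1-[2,4-bis(benzyloxy)-6-hydroxyphenyl]ethan-1-one; 4 4-(benzyloxy)benzaldehyde
Product: 5 (E)-1-[2,4-bis(benzyloxy)-6-hydroxyphenyl]-3-[4-(benzyloxy)phenyl]prop-2-en-1-one
Conditions: KOH (50% aq.), EtOH–THF, rt
Reagents that add atoms: none
Why: Claisen–Schmidt condensation; the aldehyde cannot enolise and the (E)-enone is the conjugated thermodynamic product; the free chelated phenol is needed for the ring closure of step 4.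

Step 4
Reactants: 5 (E)-1-[2,4-bis(benzyloxy)-6-hydroxyphenyl]-3-[4-(benzyloxy)phenyl]prop-2-en-1-one
Product: 7 5,7-bis(benzyloxy)-2-[4-(benzyloxy)phenyl]-4H-chromen-4-one, via flavanone 6 (not isolated)
Conditions: I2 (10 mol%), DMSO, 130 °C
Reagents that add atoms: none
Why: Iodine-mediated oxidative cyclisation of a 2'-hydroxychalcone: oxa-Michael closure to 6, α-iodination and loss of HI give the flavone, and DMSO returns HI to I2.

Step 5
Reactants: 7 5,7-bis(benzyloxy)-2-[4-(benzyloxy)phenyl]-4H-chromen-4-one
Product: 9 5,7-bis(benzyloxy)-2-[4-(benzyloxy)phenyl]-4-oxo-4H-chromene-3-carbaldehyde, via 3-lithioflavone 8 (not isolated)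
Conditions: LiN(i-Pr)2 (1.3 equiv.), THF, −78 °C; DMF, −78 to −40 °C; AcOH
Reagents that add atoms: N,N-dimethylformamide, CN(C)C=O
Why: Deprotonative lithiation of a flavone at C3, the vinylic position between the carbonyl group and the ring oxygen, then formylation of the lithio compound with DMF; the site is fixed by the acidity of C3–H, so the electron-rich C6 and C8 of ring A, which an electrophilic formylation would attack, stay untouched.

Step 6
Reactants: 3 1-[2,4-bis(benzyloxy)-6-(methoxymethoxy)phenyl]ethan-1-one; 9 5,7-bis(benzyloxy)-2-[4-(benzyloxy)phenyl]-4-oxo-4H-chromene-3-carbaldehyde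
Product: 13 (E)-1-[2,4-bis(benzyloxy)-6-(methoxymethoxy)phenyl]-3-Fl-prop-2-en-1-one, via lithium enolate 10 (not isolated), via lithium aldolate 11 (not isolated), via aldol mesylate 12 (not isolated)
Conditions: 3, LiN(i-Pr)2 (1.1 equiv.), THF, −78 °C; 9, −78 °C; MeSO2Cl then Et3N, −78 °C to rt
Reagents that add atoms: none
Why: Directed aldol addition of the preformed lithium enolate of 3 to the non-enolisable aldehyde 9, then mesylation of the aldolate and E1cB elimination to the conjugated (E)-enone; no hydroxide or amine nucleophile is present, which matters because 3-formylchromones are opened at C2 by such nucleophiles.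

Step 7
Reactants: 13 (E)-1-[2,4-bis(benzyloxy)-6-(methoxymethoxy)phenyl]-3-Fl-prop-2-en-1-one
Product: 15 rac-1-[2,4-bis(benzyloxy)-6-(methoxymethoxy)phenyl]-2-Fl-3,3-dimethoxypropan-1-one, via oxythallation adduct 14 (not isolated)
Conditions: Tl(NO3)3·3H2O (1.2 equiv.), MeOH–HC(OMe)3–CH2Cl2, rt
Reagents that add atoms: methanol, CO
Why: Proposed new method: trivalent thallium adds to the enone of 13 at the α carbon while methanol adds at the β carbon (adduct 14); flavone C3, the β-carbon substituent, then bridges to the α carbon through its O1–C2=C3 enol-ether π bond as monovalent thallium (TlNO3) leaves, the charge of the bridged ion resting on C2 between O1 and the 4-benzyloxyphenyl ring, and the bridge opens towards the methoxy-stabilised β carbon, which methanol captures as the dimethyl acetal, so that the later C3–C3 bond is formed by a 1,2-shift. The closest known reaction type is the oxidative rearrangement of 2'-oxygenated chalcones to 1,2-diaryl-3,3-dimethoxypropan-1-ones with Tl(NO3)3 in methanol (isoflavone synthesis), in which a 4-alkoxyphenyl group migrates; a chromon-3-yl migrating group has not been shown. No ring is closed, and the one new stereocentre (the α carbon) is formed as a racemate and erased in step 8, so nothing has to control it. Three selectivities are needed: methanol must add at the β carbon and thallium at the α carbon, which the donor character of the flavonyl group should direct as an alkoxyphenyl group does; the flavonyl group and not ring A must migrate, and ring A can shift only from a ketal carbon, whose formation the two ortho ether groups flanking the ketone of 13 hinder; and the α carbon must not be captured by a ring A phenol (aurone formation), which the MOM ether excludes.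

Step 8
Reactants: 15 rac-1-[2,4-bis(benzyloxy)-6-(methoxymethoxy)phenyl]-2-Fl-3,3-dimethoxypropan-1-one
Product: 18 5,7-bis(benzyloxy)-3-Fl-4H-chromen-4-one, via phenol keto acetal 16 (not isolated), via 2-methoxychromanone 17 (not isolated)
Conditions: conc. HCl, MeOH–THF, 55 °C
Reagents that add atoms: none
Why: Acid-catalysed closure of a β-keto acetal onto the ortho phenol, the closing step of the chalcone route to isoflavones: HCl in methanol removes the MOM group (16), the phenol adds to the oxocarbenium ion of the acetal (17) and methanol is eliminated to the aromatic pyranone. The racemic stereocentre of 15 disappears, and benzyl aryl ethers are stable to these conditions.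

Step 9
Reactants: 18 5,7-bis(benzyloxy)-3-Fl-4H-chromen-4-one; 19 1-(benzyloxy)-4-bromobenzene
Product: 22 (2RS,3SR)-5,7-bis(benzyloxy)-2-[4-(benzyloxy)phenyl]-3-Fl-2,3-dihydro-4H-chromen-4-one (racemic trans), via aryl Grignard reagent 20 (not isolated), via silyl enol ether 21 (not isolated)
Conditions: 19, Mg, THF, 45 °C; 18, CuBr·SMe2 (20 mol%), Me3SiCl, THF, −78 to −20 °C; 1 M HCl, THF, rt; Et3N (cat.), CH2Cl2, rt
Reagents that add atoms: none
Why: Copper-catalysed conjugate addition of an aryl Grignard reagent accelerated by Me3SiCl; chromones without a C2 substituent, isoflavones among them, take organocopper and Grignard reagents at C2, whereas the flavone half has a fully substituted β carbon and does not react. Hydrolysis of 21 protonates C3, and because C3–H is acidic a trace of amine settles the product into the 2,3-trans isomer with both large groups equatorial; the product is racemic.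

Step 10
Reactants: 22 (2RS,3SR)-5,7-bis(benzyloxy)-2-[4-(benzyloxy)phenyl]-3-Fl-2,3-dihydro-4H-chromen-4-one (racemic trans)
Product: 23 (2S,3R)-5,7-bis(benzyloxy)-2-[4-(benzyloxy)phenyl]-3-Fl-2,3-dihydro-4H-chromen-4-one
Conditions: preparative HPLC, amylose tris(3,5-dimethylphenylcarbamate) on silica, hexane–CH2Cl2–i-PrOH, rt
Reagents that add atoms: none
Why: Resolution by chromatography on a polysaccharide carbamate stationary phase, the routine method for flavanone enantiomers; no bond is made or broken, so the trans relation from step 9 is kept and the absolute configuration is selected here. The (2S,3R) fraction is to be identified by electronic circular dichroism of a debenzylated sample (Cotton-effect rule for 2S flavanones and computed spectra); the other enantiomer can be racemised with an amine base through reversible opening of ring C and recycled.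

Step 11
Reactants: 23 (2S,3R)-5,7-bis(benzyloxy)-2-[4-(benzyloxy)phenyl]-3-Fl-2,3-dihydro-4H-chromen-4-one
Product: 24 (2S,3R)-5,7-dihydroxy-2-(4-hydroxyphenyl)-3-[5,7-dihydroxy-2-(4-hydroxyphenyl)-4-oxo-4H-chromen-3-yl]-2,3-dihydro-4H-chromen-4-one
Conditions: H2 (1 atm), 10% Pd/C, EtOAc–MeOH, rt
Reagents that add atoms: none
Why: Hydrogenolysis of six benzyl aryl ethers on palladium under neutral conditions; with neither acid nor base present, C2 cannot racemise by ring opening and C3 stays trans. The flavone double bond is tetrasubstituted and conjugated to the ring oxygen and is not expected to be reduced.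

## Compound list

1 | 2',4',6'-trihydroxyacetophenone | CC(=O)c1c(O)cc(O)cc1O | starting material
2 | 1-[2,4-bis(benzyloxy)-6-hydroxyphenyl]ethan-1-one | CC(=O)c1c(O)cc(OCc2ccccc2)cc1OCc1ccccc1 | intermediate
3 | 1-[2,4-bis(benzyloxy)-6-(methoxymethoxy)phenyl]ethan-1-one | CC(=O)c1c(OCOC)cc(OCc2ccccc2)cc1OCc1ccccc1 | intermediate
4 | 4-(benzyloxy)benzaldehyde | O=Cc1ccc(OCc2ccccc2)cc1 | starting material
5 | (E)-1-[2,4-bis(benzyloxy)-6-hydroxyphenyl]-3-[4-(benzyloxy)phenyl]prop-2-en-1-one | O=C(/C=C/c1ccc(OCc2ccccc2)cc1)c1c(O)cc(OCc2ccccc2)cc1OCc1ccccc1 | intermediate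
6 | rac-5,7-bis(benzyloxy)-2-[4-(benzyloxy)phenyl]chroman-4-one | O=C1CC(c2ccc(OCc3ccccc3)cc2)Oc2cc(OCc3ccccc3)cc(OCc3ccccc3)c21 | intermediate (not isolated)
7 | 5,7-bis(benzyloxy)-2-[4-(benzyloxy)phenyl]-4H-chromen-4-one | O=c1cc(-c2ccc(OCc3ccccc3)cc2)oc2cc(OCc3ccccc3)cc(OCc3ccccc3)c12 | intermediate
8 | 5,7-bis(benzyloxy)-2-[4-(benzyloxy)phenyl]-3-lithio-4H-chromen-4-one | [Li]c1c(-c2ccc(OCc3ccccc3)cc2)oc2cc(OCc3ccccc3)cc(OCc3ccccc3)c2c1=O | intermediate (not isolated)
9 | 5,7-bis(benzyloxy)-2-[4-(benzyloxy)phenyl]-4-oxo-4H-chromene-3-carbaldehyde | O=Cc1c(-c2ccc(OCc3ccccc3)cc2)oc2cc(OCc3ccccc3)cc(OCc3ccccc3)c2c1=O | intermediate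
10 | lithium enolate of 3 | [Li]OC(=C)c1c(OCOC)cc(OCc2ccccc2)cc1OCc1ccccc1 | intermediate (not isolated)
11 | lithium rac-3-[2,4-bis(benzyloxy)-6-(methoxymethoxy)phenyl]-1-Fl-3-oxopropan-1-olate | [Li]OC(CC(=O)c1c(OCOC)cc(OCc2ccccc2)cc1OCc1ccccc1)c1c(-c2ccc(OCc3ccccc3)cc2)oc2cc(OCc3ccccc3)cc(OCc3ccccc3)c2c1=O | intermediate (not isolated)
12 | rac-3-[2,4-bis(benzyloxy)-6-(methoxymethoxy)phenyl]-1-Fl-3-oxopropyl methanesulfonate | CS(=O)(=O)OC(CC(=O)c1c(OCOC)cc(OCc2ccccc2)cc1OCc1ccccc1)c1c(-c2ccc(OCc3ccccc3)cc2)oc2cc(OCc3ccccc3)cc(OCc3ccccc3)c2c1=O | intermediate (not isolated)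
13 | (E)-1-[2,4-bis(benzyloxy)-6-(methoxymethoxy)phenyl]-3-Fl-prop-2-en-1-one | O=C(/C=C/c1c(-c2ccc(OCc3ccccc3)cc2)oc2cc(OCc3ccccc3)cc(OCc3ccccc3)c2c1=O)c1c(OCOC)cc(OCc2ccccc2)cc1OCc1ccccc1 | intermediate
14 | 1-[2,4-bis(benzyloxy)-6-(methoxymethoxy)phenyl]-2-[bis(nitrooxy)thallanyl]-3-Fl-3-methoxypropan-1-one (stereoisomer mixture) | COC(C([Tl](O[N+](=O)[O-])O[N+](=O)[O-])C(=O)c1c(OCOC)cc(OCc2ccccc2)cc1OCc1ccccc1)c1c(-c2ccc(OCc3ccccc3)cc2)oc2cc(OCc3ccccc3)cc(OCc3ccccc3)c2c1=O | intermediate (not isolated)
15 | rac-1-[2,4-bis(benzyloxy)-6-(methoxymethoxy)phenyl]-2-Fl-3,3-dimethoxypropan-1-one | COC(OC)C(C(=O)c1c(OCOC)cc(OCc2ccccc2)cc1OCc1ccccc1)c1c(-c2ccc(OCc3ccccc3)cc2)oc2cc(OCc3ccccc3)cc(OCc3ccccc3)c2c1=O | intermediate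
16 | rac-1-[2,4-bis(benzyloxy)-6-hydroxyphenyl]-2-Fl-3,3-dimethoxypropan-1-one | COC(OC)C(C(=O)c1c(O)cc(OCc2ccccc2)cc1OCc1ccccc1)c1c(-c2ccc(OCc3ccccc3)cc2)oc2cc(OCc3ccccc3)cc(OCc3ccccc3)c2c1=O | intermediate (not isolated)
17 | 5,7-bis(benzyloxy)-3-Fl-2-methoxychroman-4-one (stereoisomer mixture) | COC1Oc2cc(OCc3ccccc3)cc(OCc3ccccc3)c2C(=O)C1c1c(-c2ccc(OCc3ccccc3)cc2)oc2cc(OCc3ccccc3)cc(OCc3ccccc3)c2c1=O | intermediate (not isolated)
18 | 5,7-bis(benzyloxy)-3-Fl-4H-chromen-4-one | O=c1c(-c2c(-c3ccc(OCc4ccccc4)cc3)oc3cc(OCc4ccccc4)cc(OCc4ccccc4)c3c2=O)coc2cc(OCc3ccccc3)cc(OCc3ccccc3)c12 | intermediate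
19 | 1-(benzyloxy)-4-bromobenzene | Brc1ccc(OCc2ccccc2)cc1 | starting material
20 | [4-(benzyloxy)phenyl]magnesium bromide | Br[Mg]c1ccc(OCc2ccccc2)cc1 | intermediate (not isolated)
21 | rac-5,7-bis(benzyloxy)-2-[4-(benzyloxy)phenyl]-3-Fl-4-(trimethylsilyloxy)-2H-chromene | C[Si](C)(C)OC1=C(c2c(-c3ccc(OCc4ccccc4)cc3)oc3cc(OCc4ccccc4)cc(OCc4ccccc4)c3c2=O)C(c2ccc(OCc3ccccc3)cc2)Oc2cc(OCc3ccccc3)cc(OCc3ccccc3)c21 | intermediate (not isolated)
22 | (2RS,3SR)-5,7-bis(benzyloxy)-2-[4-(benzyloxy)phenyl]-3-Fl-2,3-dihydro-4H-chromen-4-one (racemic trans; both enantiomers written) | O=C1c2c(OCc3ccccc3)cc(OCc3ccccc3)cc2O[C@H](c2ccc(OCc3ccccc3)cc2)[C@H]1c1c(-c2ccc(OCc3ccccc3)cc2)oc2cc(OCc3ccccc3)cc(OCc3ccccc3)c2c1=O.O=C1c2c(OCc3ccccc3)cc(OCc3ccccc3)cc2O[C@@H](c2ccc(OCc3ccccc3)cc2)[C@@H]1c1c(-c2ccc(OCc3ccccc3)cc2)oc2cc(OCc3ccccc3)cc(OCc3ccccc3)c2c1=O | intermediate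
23 | (2S,3R)-5,7-bis(benzyloxy)-2-[4-(benzyloxy)phenyl]-3-Fl-2,3-dihydro-4H-chromen-4-one | O=C1c2c(OCc3ccccc3)cc(OCc3ccccc3)cc2O[C@H](c2ccc(OCc3ccccc3)cc2)[C@H]1c1c(-c2ccc(OCc3ccccc3)cc2)oc2cc(OCc3ccccc3)cc(OCc3ccccc3)c2c1=O | intermediate
24 | (2S,3R)-5,7-dihydroxy-2-(4-hydroxyphenyl)-3-[5,7-dihydroxy-2-(4-hydroxyphenyl)-4-oxo-4H-chromen-3-yl]-2,3-dihydro-4H-chromen-4-one | O=C1c2c(O)cc(O)cc2O[C@H](c2ccc(O)cc2)[C@H]1c1c(-c2ccc(O)cc2)oc2cc(O)cc(O)c2c1=O | target

## Step count and least certain steps

Total: 11 steps. Longest linear sequence: 10 steps (steps 1, 3, 4, 5, 6, 7, 8, 9, 10, 11; from 1 through 2, 5, 7, 9, 13, 15, 18, 22 and 23 to 24).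

**Step 7 (key step, the one reaction without precedent).** The flavonyl group may fail to migrate, because its C4 carbonyl pulls against the donation from O1 and makes C3 a poorer bridging group than an alkoxyphenyl ring. The thallated intermediate would then be consumed by solvolysis at the α carbon or by capture by the flavone carbonyl oxygen, which can reach the α carbon through a five-membered ring. Ketal formation at the ketone followed by a shift of ring A is the other competing course. The fallback uses known chemistry; it sets out from 2 and 7 and returns at 18. Ketone 2 is condensed with Me2NCH(OMe)2 to (E)-1-[2,4-bis(benzyloxy)-6-hydroxyphenyl]-3-(dimethylamino)prop-2-en-1-one F1. Iodine cyclises F1 with loss of dimethylamine to 5,7-bis(benzyloxy)-3-iodo-4H-chromen-4-one F2. Flavone 7 is lithiated as in step 5 (8) and transmetallated with ZnCl2 to the chlorozinc flavone F3. Negishi coupling of F2 and F3 with Pd(PPh3)4 gives 18, and steps 9 to 11 follow. This replaces the rearrangement by a cross-coupling of the two C3 positions.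

**Step 9.** Addition at C2 may be blocked by the shielding of the neighbouring flavonyl group and by the low electrophilicity of the 5,7-dialkoxychromone, and the Grignard reagent may instead add to a carbonyl group. The fallback sets out from 18 and returns at 22. Aqueous NaOH in EtOH–THF opens the pyranone ring that has no C2 substituent and removes C2 as formate, giving 1-[2,4-bis(benzyloxy)-6-hydroxyphenyl]-2-Fl-ethan-1-one F4. F4 is condensed with aldehyde 4 (piperidine, EtOH, reflux) by Knoevenagel condensation and oxa-Michael ring closure to 22, the classical route from deoxybenzoins to trans-2,3-diarylchromanones. The aryl ring then enters as an electrophile, not as a nucleophile.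

**Step 5.** Metalation may occur at a benzylic ether position or on ring A, or the 3-lithio compound may open by β-elimination of the phenoxide before DMF reacts. The fallback sets out from 7 and returns at 9. Iodination with I2 and (NH4)2Ce(NO3)6 in MeCN gives 5,7-bis(benzyloxy)-2-[4-(benzyloxy)phenyl]-3-iodo-4H-chromen-4-one F5. Reductive carbonylation of F5 (Pd(OAc)2, 1,3-bis(diphenylphosphino)propane, CO, Et3SiH, Na2CO3, DMF) gives 9. No organolithium at C3 is involved.

**Step 6.** The aldolate may revert by retro-aldol cleavage before it is mesylated, or the enolate may add in conjugate fashion to the pyranone ring. The fallback sets out from 3 and 9 and returns at 13. Enolate 10 is brominated with N-bromosuccinimide to 2-bromo-1-[2,4-bis(benzyloxy)-6-(methoxymethoxy)phenyl]ethan-1-one F6. PPh3 converts F6 into the phosphonium bromide F7, and Na2CO3 gives the stabilised ylide F8. Wittig reaction of F8 with 9 in toluene at 100 °C gives the (E)-enone 13 without any enolate meeting the aldehyde.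

**Step 11.** Over-reduction may occur (hydrogenolysis of the benzylic C2–O1 bond or saturation of the flavone), or 24 may racemise if the work-up is not kept neutral. The fallback sets out from 23 and returns at 24: Lewis-acid debenzylation with BCl3 and pentamethylbenzene as benzyl-cation trap in CH2Cl2 at −78 °C, which uses no hydrogen and no metal surface.

## Further compounds

F1 | step 7 | (E)-1-[2,4-bis(benzyloxy)-6-hydroxyphenyl]-3-(dimethylamino)prop-2-en-1-one | CN(C)/C=C/C(=O)c1c(O)cc(OCc2ccccc2)cc1OCc1ccccc1
F2 | step 7 | 5,7-bis(benzyloxy)-3-iodo-4H-chromen-4-one | O=c1c(I)coc2cc(OCc3ccccc3)cc(OCc3ccccc3)c12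
F3 | step 7 | chloro{5,7-bis(benzyloxy)-2-[4-(benzyloxy)phenyl]-4-oxo-4H-chromen-3-yl}zinc | Cl[Zn]c1c(-c2ccc(OCc3ccccc3)cc2)oc2cc(OCc3ccccc3)cc(OCc3ccccc3)c2c1=O
F4 | step 9 | 1-[2,4-bis(benzyloxy)-6-hydroxyphenyl]-2-{5,7-bis(benzyloxy)-2-[4-(benzyloxy)phenyl]-4-oxo-4H-chromen-3-yl}ethan-1-one | O=C(Cc1c(-c2ccc(OCc3ccccc3)cc2)oc2cc(OCc3ccccc3)cc(OCc3ccccc3)c2c1=O)c1c(O)cc(OCc2ccccc2)cc1OCc1ccccc1
F5 | step 5 | 5,7-bis(benzyloxy)-2-[4-(benzyloxy)phenyl]-3-iodo-4H-chromen-4-one | O=c1c(I)c(-c2ccc(OCc3ccccc3)cc2)oc2cc(OCc3ccccc3)cc(OCc3ccccc3)c12
F6 | step 6 | 2-bromo-1-[2,4-bis(benzyloxy)-6-(methoxymethoxy)phenyl]ethan-1-one | BrCC(=O)c1c(OCOC)cc(OCc2ccccc2)cc1OCc1ccccc1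
F7 | step 6 | {2-[2,4-bis(benzyloxy)-6-(methoxymethoxy)phenyl]-2-oxoethyl}triphenylphosphonium bromide | [Br-].O=C(C[P+](c1ccccc1)(c1ccccc1)c1ccccc1)c1c(OCOC)cc(OCc2ccccc2)cc1OCc1ccccc1
F8 | step 6 | 1-[2,4-bis(benzyloxy)-6-(methoxymethoxy)phenyl]-2-(triphenyl-λ5-phosphanylidene)ethan-1-one | O=C(C=P(c1ccccc1)(c1ccccc1)c1ccccc1)c1c(OCOC)cc(OCc2ccccc2)cc1OCc1ccccc1
F0 | step 11 | none | none
A1 | alternative 1 | 2-diazo-1-{2-(tert-butyldimethylsilyloxy)-4-(methoxymethoxy)-6-[4-(methoxymethoxy)benzyloxy]phenyl}-2-{5,7-bis(methoxymethoxy)-2-[4-(methoxymethoxy)phenyl]-4-oxo-4H-chromen-3-yl}ethan-1-one | [N-]=[N+]=C(C(=O)c1c(O[Si](C)(C)C(C)(C)C)cc(OCOC)cc1OCc1ccc(OCOC)cc1)c1c(-c2ccc(OCOC)cc2)oc2cc(OCOC)cc(OCOC)c2c1=O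
A2 | alternative 1 | (2S,3R) target as 5-O-tert-butyldimethylsilyl pentakis(methoxymethyl) ether | O=C1c2c(O[Si](C)(C)C(C)(C)C)cc(OCOC)cc2O[C@H](c2ccc(OCOC)cc2)[C@H]1c1c(-c2ccc(OCOC)cc2)oc2cc(OCOC)cc(OCOC)c2c1=O
A3 | alternative 2 | 3,5-bis(benzyloxy)-2-(hydroxymethyl)phenol | OCc1c(O)cc(OCc2ccccc2)cc1OCc1ccccc1
A4 | alternative 2 | (E)-5,7-bis(benzyloxy)-2-[4-(benzyloxy)phenyl]-3-[4-(benzyloxy)styryl]-4H-chromen-4-one | O=c1c(/C=C/c2ccc(OCc3ccccc3)cc2)c(-c2ccc(OCc3ccccc3)cc2)oc2cc(OCc3ccccc3)cc(OCc3ccccc3)c12
A5 | alternative 2 | (2S,3R)-trans-2-aryl-3-(flavon-3-yl)flavan hexabenzyl ether | C1c2c(OCc3ccccc3)cc(OCc3ccccc3)cc2O[C@H](c2ccc(OCc3ccccc3)cc2)[C@H]1c1c(-c2ccc(OCc3ccccc3)cc2)oc2cc(OCc3ccccc3)cc(OCc3ccccc3)c2c1=O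
A6 | alternative 3 | 3,3'-biapigenin hexakis(methoxymethyl) ether | O=c1c(-c2c(-c3ccc(OCOC)cc3)oc3cc(OCOC)cc(OCOC)c3c2=O)c(-c2ccc(OCOC)cc2)oc2cc(OCOC)cc(OCOC)c12
A7 | alternative 3 | (2S,3R) target as hexakis(methoxymethyl) ether | O=C1c2c(OCOC)cc(OCOC)cc2O[C@H](c2ccc(OCOC)cc2)[C@H]1c1c(-c2ccc(OCOC)cc2)oc2cc(OCOC)cc(OCOC)c2c1=O
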